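**Plan**
- The target is the (2R,3R) flavan-3-ol (epicatechin skeleton) acylated at O3 by 3-hydroxy-4,5-dimethoxybenzoic acid. C4 is the only CH2 of ring C and its neighbour C3 carries the ester oxygen, so C3–C4 is cut as an enol-ester double bond C3=C4 between a vinyl group on ring A and a 1-acyloxyvinyl group on C2 (ring-closing metathesis).
- Further cuts: the vinylic C3–O bond (carboxylic acid plus terminal alkyne), the O1–C2 aryl ether (Mitsunobu) and the C2–C3 bond (alkynylation of the ring B aldehyde).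
- Forward: rings A, B and D are bought as benzenes. The chain ArCH(OAr)–C≡CH is assembled, the ring D acid is added across the alkyne, and ring C is closed last by metathesis.
- One hydrogenation then saturates C3=C4 and frees the five phenols.
- Stereochemistry: C2 comes from a catalytic asymmetric alkynylation (S carbinol) followed by Mitsunobu inversion. C3 comes from syn addition of H2 to the face of C3=C4 opposite ring B, which leaves the ester cis to the aryl group.

Key step: step 8

Assumption: in step 4 the ProPhenol antipode that delivers the alkynyl group to the Re face of the aldehyde is used (both antipodes are sold); the sense is to be checked on the first batch by MTPA ester analysis.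

**Step 1**
Reactants: 1 2,4,6-trihydroxybenzaldehyde
Product: 2 4,6-bis(benzyloxy)-2-hydroxybenzaldehyde
Conditions: BnBr (2.05 equiv), K2CO3 (2.2 equiv), DMF, 0 °C to rt
Reagents that add atoms: benzyl bromide, BrCc1ccccc1
Why: Williamson ether synthesis; the 4-OH and one ortho OH are alkylated, while the last ortho OH is held by a hydrogen bond to the formyl oxygen and reacts far more slowly, so two equivalents of halide should stop at the dibenzyl ether.

**Step 2**
Reactants: 2 4,6-bis(benzyloxy)-2-hydroxybenzaldehyde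
Product: 3 3,5-bis(benzyloxy)-2-ethenylphenol
Conditions: Ph3PCH3Br (2.6 equiv), KOtBu (2.5 equiv), THF, 0 to 40 °C; aq NH4Cl
Reagents that add atoms: methyltriphenylphosphonium bromide, C[P+](c1ccccc1)(c1ccccc1)c1ccccc1.[Br-]
Why: Wittig methylenation; one equivalent of ylide is spent on the phenol and the excess converts the formyl group of the phenoxide into the vinyl group, as is usual for salicylaldehydes.

**Step 3**
Reactants: 4 3-hydroxy-4,5-dimethoxybenzoic acid
Product: 6 3-(benzyloxy)-4,5-dimethoxybenzoic acid, via benzyl ester 5 (not isolated)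
Conditions: BnBr (2.3 equiv), K2CO3, DMF, 60 °C; then aq NaOH, MeOH, 60 °C; HCl to pH 2
Reagents that add atoms: benzyl bromide, BrCc1ccccc1; sodium hydroxide, [Na+].[OH-]
Why: Williamson etherification with concurrent benzyl ester formation, then saponification in the same flask, returns the free acid with its phenol masked as a benzyl ether that the final hydrogenolysis removes.

**Step 4**
Reactants: 7 3,4-bis(benzyloxy)benzaldehyde; 8 ethynyltrimethylsilane
Product: 9 (1S)-1-[3,4-bis(benzyloxy)phenyl]-3-(trimethylsilyl)prop-2-yn-1-ol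
Conditions: Me2Zn (3 equiv), ProPhenol ligand (2,6-bis{[2-(hydroxydiphenylmethyl)pyrrolidin-1-yl]methyl}-4-methylphenol, 10 mol%), Ph3P=O (20 mol%), toluene, 0 °C; aq NH4Cl
Reagents that add atoms: none
Why: Catalytic asymmetric alkynylation of an aldehyde; the alkynylzinc made from 8 and Me2Zn is delivered inside the chiral dinuclear zinc–ProPhenol complex to the Re face of the aldehyde, which sets the carbinol centre as S by catalyst control.

**Step 5**
Reactants: 9 (1S)-1-[3,4-bis(benzyloxy)phenyl]-3-(trimethylsilyl)prop-2-yn-1-ol; 3 3,5-bis(benzyloxy)-2-ethenylphenol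
Product: 10 {(3R)-3-[3,4-bis(benzyloxy)phenyl]-3-[3,5-bis(benzyloxy)-2-ethenylphenoxy]prop-1-yn-1-yl}trimethylsilane
Conditions: PPh3, DIAD, toluene, −20 °C to rt
Reagents that add atoms: none
Why: Mitsunobu etherification; the phenoxide displaces the oxyphosphonium group in an SN2 step with inversion, turning the S carbinol into the ether with the arrangement needed at C2 (R by the priority rules), and the non-polar solvent and low temperature hold back ionisation of the electron-rich benzylic centre.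

**Step 6**
Reactants: 10 {(3R)-3-[3,4-bis(benzyloxy)phenyl]-3-[3,5-bis(benzyloxy)-2-ethenylphenoxy]prop-1-yn-1-yl}trimethylsilane
Product: 11 1,5-bis(benzyloxy)-3-{[(1S)-1-[3,4-bis(benzyloxy)phenyl]prop-2-yn-1-yl]oxy}-2-ethenylbenzene
Conditions: K2CO3 (0.2 equiv), MeOH/THF, 0 °C
Reagents that add atoms: none
Why: Base-catalysed protodesilylation of an alkynylsilane by methoxide, mild enough to leave the propargylic C–H alone; the descriptor changes from R to S only because ethynyl ranks below aryl, the arrangement in space being unchanged.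

**Step 7**
Reactants: 11 1,5-bis(benzyloxy)-3-{[(1S)-1-[3,4-bis(benzyloxy)phenyl]prop-2-yn-1-yl]oxy}-2-ethenylbenzene; 6 3-(benzyloxy)-4,5-dimethoxybenzoic acid
Product: 12 (3R)-3-[3,4-bis(benzyloxy)phenyl]-3-[3,5-bis(benzyloxy)-2-ethenylphenoxy]prop-1-en-2-yl 3-(benzyloxy)-4,5-dimethoxybenzoate
Conditions: [RuCl2(p-cymene)]2 (2 mol%), P(2-furyl)3 (4 mol%), Na2CO3 (8 mol%), toluene, 50 °C
Reagents that add atoms: none
Why: Ruthenium-catalysed Markovnikov hydro-acyloxylation of a terminal alkyne; the carboxylate attacks the internal carbon of the alkyne bound to divalent ruthenium and protonolysis releases the geminal enol ester under nearly neutral conditions that should leave the C2 centre, the styrene and the benzyl ethers untouched.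

**Step 8**
Reactants: 12 (3R)-3-[3,4-bis(benzyloxy)phenyl]-3-[3,5-bis(benzyloxy)-2-ethenylphenoxy]prop-1-en-2-yl 3-(benzyloxy)-4,5-dimethoxybenzoate
Product: 13 (2R)-5,7-bis(benzyloxy)-2-[3,4-bis(benzyloxy)phenyl]-2H-chromen-3-yl 3-(benzyloxy)-4,5-dimethoxybenzoate
Conditions: second-generation Grubbs catalyst (H2IMes)(PCy3)Cl2Ru=CHPh (5 mol%), 1,4-benzoquinone (10 mol%), toluene (0.005 M), 80 °C, argon sparge
Reagents that add atoms: none
Why: Ring-closing olefin metathesis: the ruthenium benzylidene exchanges onto the ring A vinyl group, the only monosubstituted olefin, the resulting styrenyl alkylidene adds across the tethered 1-acyloxyvinyl group in a [2+2] step, and cycloreversion of the ruthenacyclobutane releases the C3=C4 bond and Ru=CH2, with ethylene as the only by-product. The closest known reactions are the metathesis closure of 2-vinylphenyl allyl ethers to 2H-chromenes and the ring-closing metathesis of geminal enol esters and silyl enol ethers to cyclic enol derivatives. Ring C closes as a six-membered ring by intramolecular alkylidene transfer, the new double bond lying inside the ring. No stereocentre is made and C2 is carried through; because initiation on the hindered, acyloxy-bearing 1,1-disubstituted olefin is slow, ruthenium should not come to rest on C3 as a deactivated oxygen-substituted carbene. The selectivity needed is ring closure over styrene homodimerisation and over migration of the double bond to C2=C3, which would erase C2; high dilution with removal of ethylene serves the first, and 1,4-benzoquinone, which intercepts ruthenium hydrides, serves the second.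

**Step 9**
Reactants: 13 (2R)-5,7-bis(benzyloxy)-2-[3,4-bis(benzyloxy)phenyl]-2H-chromen-3-yl 3-(benzyloxy)-4,5-dimethoxybenzoate
Product: 15 (2R,3R)-2-(3,4-dihydroxyphenyl)-5,7-dihydroxy-3,4-dihydro-2H-chromen-3-yl 3-hydroxy-4,5-dimethoxybenzoate, via pentabenzyl flavan ester 14 (not isolated)
Conditions: H2 (1 atm), 10% Pd/C, THF/EtOAc (1:1), rt
Reagents that add atoms: none
Why: Heterogeneous hydrogenation adds H2 syn to C3=C4 from the face opposite the pseudo-axial ring B on C2, so the new C3–H is trans to the aryl group and the ester cis (3R, substrate control), after which hydrogenolysis removes the five benzyl ethers while the aryl ester and the cyclic C2–O1 ether are expected to stay, as they do in benzylated catechin esters.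

**Compound list**
1 | 2,4,6-trihydroxybenzaldehyde | O=Cc1c(O)cc(O)cc1O | starting material
2 | 4,6-bis(benzyloxy)-2-hydroxybenzaldehyde | O=Cc1c(O)cc(OCc2ccccc2)cc1OCc1ccccc1 | intermediate
3 | 3,5-bis(benzyloxy)-2-ethenylphenol | C=Cc1c(O)cc(OCc2ccccc2)cc1OCc1ccccc1 | intermediate
4 | 3-hydroxy-4,5-dimethoxybenzoic acid | COc1cc(C(=O)O)cc(O)c1OC | starting material
5 | benzyl 3-(benzyloxy)-4,5-dimethoxybenzoate | COc1cc(C(=O)OCc2ccccc2)cc(OCc2ccccc2)c1OC | intermediate
6 | 3-(benzyloxy)-4,5-dimethoxybenzoic acid | COc1cc(C(=O)O)cc(OCc2ccccc2)c1OC | intermediate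
7 | 3,4-bis(benzyloxy)benzaldehyde | O=Cc1ccc(OCc2ccccc2)c(OCc2ccccc2)c1 | starting material
8 | ethynyltrimethylsilane | C#C[Si](C)(C)C | starting material
9 | (1S)-1-[3,4-bis(benzyloxy)phenyl]-3-(trimethylsilyl)prop-2-yn-1-ol | C[Si](C)(C)C#C[C@@H](O)c1ccc(OCc2ccccc2)c(OCc2ccccc2)c1 | intermediate
10 | {(3R)-3-[3,4-bis(benzyloxy)phenyl]-3-[3,5-bis(benzyloxy)-2-ethenylphenoxy]prop-1-yn-1-yl}trimethylsilane | C[Si](C)(C)C#C[C@H](Oc1cc(OCc2ccccc2)cc(OCc2ccccc2)c1C=C)c1ccc(OCc2ccccc2)c(OCc2ccccc2)c1 | intermediate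
11 | 1,5-bis(benzyloxy)-3-{[(1S)-1-[3,4-bis(benzyloxy)phenyl]prop-2-yn-1-yl]oxy}-2-ethenylbenzene | C#C[C@H](Oc1cc(OCc2ccccc2)cc(OCc2ccccc2)c1C=C)c1ccc(OCc2ccccc2)c(OCc2ccccc2)c1 | intermediate
12 | (3R)-3-[3,4-bis(benzyloxy)phenyl]-3-[3,5-bis(benzyloxy)-2-ethenylphenoxy]prop-1-en-2-yl 3-(benzyloxy)-4,5-dimethoxybenzoate | C=C(OC(=O)c1cc(OC)c(OC)c(OCc2ccccc2)c1)[C@H](Oc1cc(OCc2ccccc2)cc(OCc2ccccc2)c1C=C)c1ccc(OCc2ccccc2)c(OCc2ccccc2)c1 | intermediate
13 | (2R)-5,7-bis(benzyloxy)-2-[3,4-bis(benzyloxy)phenyl]-2H-chromen-3-yl 3-(benzyloxy)-4,5-dimethoxybenzoate | COc1cc(C(=O)OC2=Cc3c(OCc4ccccc4)cc(OCc4ccccc4)cc3O[C@@H]2c2ccc(OCc3ccccc3)c(OCc3ccccc3)c2)cc(OCc2ccccc2)c1OC | intermediate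
14 | (2R,3R)-5,7-bis(benzyloxy)-2-[3,4-bis(benzyloxy)phenyl]-3,4-dihydro-2H-chromen-3-yl 3-(benzyloxy)-4,5-dimethoxybenzoate | COc1cc(C(=O)O[C@@H]2Cc3c(OCc4ccccc4)cc(OCc4ccccc4)cc3O[C@@H]2c2ccc(OCc3ccccc3)c(OCc3ccccc3)c2)cc(OCc2ccccc2)c1OC | intermediate
15 | (2R,3R)-2-(3,4-dihydroxyphenyl)-5,7-dihydroxy-3,4-dihydro-2H-chromen-3-yl 3-hydroxy-4,5-dimethoxybenzoate | COc1cc(C(=O)O[C@@H]2Cc3c(O)cc(O)cc3O[C@@H]2c2ccc(O)c(O)c2)cc(O)c1OC | target

**Step count**
Total: 9 steps. Longest linear sequence: 7 steps (steps 1, 2, 5, 6, 7, 8, 9).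

**Steps most likely to fail**

Step 8 (ring-closing metathesis). The styrenyl alkylidene may fail to engage the hindered, acyloxy-substituted 1,1-disubstituted olefin, so that styrene homodimerisation and catalyst decay take over, or double-bond migration may erase C2. The fallback sets out from 11 and comes back to the route at 14.
- Semi-hydrogenation of the alkyne (H2, Pd/CaCO3 poisoned with Pb(OAc)2, quinoline, EtOAc) should give the bis-olefin 1,5-bis(benzyloxy)-3-{[(1S)-1-[3,4-bis(benzyloxy)phenyl]prop-2-en-1-yl]oxy}-2-ethenylbenzene F1.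
- Ring-closing metathesis of this plain 2-vinylphenyl allyl ether with the second-generation Grubbs catalyst (H2IMes)(PCy3)Cl2Ru=CHPh should give (2S)-5,7-bis(benzyloxy)-2-[3,4-bis(benzyloxy)phenyl]-2H-chromene F2 (same arrangement at C2, descriptor changed by priority only).
- Hydroboration–oxidation (BH3·THF, then NaOH/H2O2) anti to ring B should give the 2,3-trans alcohol (2R,3S)-5,7-bis(benzyloxy)-2-[3,4-bis(benzyloxy)phenyl]-3,4-dihydro-2H-chromen-3-ol F3.
- Oxidation with the periodinane DMP should give (2R)-5,7-bis(benzyloxy)-2-[3,4-bis(benzyloxy)phenyl]-2H-chromen-3(4H)-one F4.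
- Reduction with LiBH(s-Bu)3 at −78 °C from the face opposite ring B should give the 2,3-cis alcohol (2R,3R)-5,7-bis(benzyloxy)-2-[3,4-bis(benzyloxy)phenyl]-3,4-dihydro-2H-chromen-3-ol F5.
- Steglich esterification of that alcohol with acid 6 (DCC, DMAP, CH2Cl2) gives 14, and hydrogenolysis under the conditions of step 9 gives 15.

Step 7 (hydro-acyloxylation). The carboxylate may add at the terminal carbon through a vinylidene path, or addition at the hindered propargylic alkyne may be too slow. The fallback sets out from 11 and comes back at 12.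
- Copper-catalysed α-selective protoboration ((SIMes)CuCl, i.e. (1,3-dimesitylimidazolidin-2-ylidene)copper chloride, NaOtBu, B2pin2, MeOH, THF, −40 °C), which places boron on the internal carbon of propargylic ethers, should give 2-{(3S)-3-[3,4-bis(benzyloxy)phenyl]-3-[3,5-bis(benzyloxy)-2-ethenylphenoxy]prop-1-en-2-yl}-4,4,5,5-tetramethyl-1,3,2-dioxaborolane F6.
- Aqueous KHF2 in MeOH should convert it into potassium {(3S)-3-[3,4-bis(benzyloxy)phenyl]-3-[3,5-bis(benzyloxy)-2-ethenylphenoxy]prop-1-en-2-yl}trifluoroborate F7.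
- A Chan–Lam-type oxidative C–O coupling of that salt with acid 6 (CuBr, DMAP, 4 Å molecular sieves, O2, MeCN, 60 °C) should give enol ester 12.

Step 5 (Mitsunobu etherification). The oxyphosphonium intermediate may ionise at the electron-rich benzylic, propargylic carbon, which would erode the enantiomeric purity of C2. The fallback sets out from 9 and comes back at 11.
- Desilylation (K2CO3, MeOH) should give (1R)-1-[3,4-bis(benzyloxy)phenyl]prop-2-yn-1-ol F8.
- Acetylation (Ac2O, Et3N, DMAP) should give (1R)-1-[3,4-bis(benzyloxy)phenyl]prop-2-yn-1-yl acetate F9.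
- Copper-catalysed enantioselective propargylic etherification with phenol 3 ((CuOTf)2·C6H6, a chiral 2,6-bis(oxazolinyl)pyridine ligand, iPr2NEt, low temperature) runs through a copper allenylidene. The ligand, not the carbinol, therefore sets the configuration of the new C–O bond, and the antipode that gives the S ether leads directly to 11.

**Further compounds**
F1 | step 8 | 1,5-bis(benzyloxy)-3-{[(1S)-1-[3,4-bis(benzyloxy)phenyl]prop-2-en-1-yl]oxy}-2-ethenylbenzene | C=C[C@H](Oc1cc(OCc2ccccc2)cc(OCc2ccccc2)c1C=C)c1ccc(OCc2ccccc2)c(OCc2ccccc2)c1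
F2 | step 8 | (2S)-5,7-bis(benzyloxy)-2-[3,4-bis(benzyloxy)phenyl]-2H-chromene | C1=Cc2c(OCc3ccccc3)cc(OCc3ccccc3)cc2O[C@@H]1c1ccc(OCc2ccccc2)c(OCc2ccccc2)c1
F3 | step 8 | (2R,3S)-5,7-bis(benzyloxy)-2-[3,4-bis(benzyloxy)phenyl]-3,4-dihydro-2H-chromen-3-ol | O[C@H]1Cc2c(OCc3ccccc3)cc(OCc3ccccc3)cc2O[C@@H]1c1ccc(OCc2ccccc2)c(OCc2ccccc2)c1
F4 | step 8 | (2R)-5,7-bis(benzyloxy)-2-[3,4-bis(benzyloxy)phenyl]-2H-chromen-3(4H)-one | O=C1Cc2c(OCc3ccccc3)cc(OCc3ccccc3)cc2O[C@@H]1c1ccc(OCc2ccccc2)c(OCc2ccccc2)c1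
F5 | step 8 | (2R,3R)-5,7-bis(benzyloxy)-2-[3,4-bis(benzyloxy)phenyl]-3,4-dihydro-2H-chromen-3-ol | O[C@@H]1Cc2c(OCc3ccccc3)cc(OCc3ccccc3)cc2O[C@@H]1c1ccc(OCc2ccccc2)c(OCc2ccccc2)c1
F6 | step 7 | 2-{(3S)-3-[3,4-bis(benzyloxy)phenyl]-3-[3,5-bis(benzyloxy)-2-ethenylphenoxy]prop-1-en-2-yl}-4,4,5,5-tetramethyl-1,3,2-dioxaborolane | C=C(B1OC(C)(C)C(C)(C)O1)[C@H](Oc1cc(OCc2ccccc2)cc(OCc2ccccc2)c1C=C)c1ccc(OCc2ccccc2)c(OCc2ccccc2)c1
F7 | step 7 | potassium {(3S)-3-[3,4-bis(benzyloxy)phenyl]-3-[3,5-bis(benzyloxy)-2-ethenylphenoxy]prop-1-en-2-yl}trifluoroborate | [K+].C=C([B-](F)(F)F)[C@H](Oc1cc(OCc2ccccc2)cc(OCc2ccccc2)c1C=C)c1ccc(OCc2ccccc2)c(OCc2ccccc2)c1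
F8 | step 5 | (1R)-1-[3,4-bis(benzyloxy)phenyl]prop-2-yn-1-ol | C#C[C@@H](O)c1ccc(OCc2ccccc2)c(OCc2ccccc2)c1
F9 | step 5 | (1R)-1-[3,4-bis(benzyloxy)phenyl]prop-2-yn-1-yl acetate | C#C[C@@H](OC(C)=O)c1ccc(OCc2ccccc2)c(OCc2ccccc2)c1
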